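Target **22** is methyl 3β-angeloyloxy-5α-hydroperoxyeudesma-4(15),11(13)-dien-12-oate, (3S,5S,7R,10S). Eudesmane numbering is used for all bicyclic compounds and, for clarity, for the carbons of the open-chain precursors; α/β refer to the usual drawing with the C10 methyl group β.

## The problem

Compound **22** is a eudesmane in which ring A (C1–C5, C10) and ring B (C5–C10) share the C5–C10 bond, C10 being an all-carbon quaternary centre and the neighbouring C5 a fully substituted carbon that carries the hydroperoxide. Of its four stereocentres (3β-O, 5α-OO, 7β-C, 10β-CH3), C7 lies far from all functionality and is best bought from the chiral pool; it can then set C10 through a chair-shaped ring B, and the axial C10 methyl group in turn shields the β-face for the later bond formations at C3 and C5. Three groups do not tolerate rough treatment: the tertiary allylic hydroperoxide (reductants, acid, base, metals), the angelate (Z→E isomerisation to the tiglate by base, nucleophilic catalysts or energy transfer) and the methyl 2-alkylpropenoate (Michael acceptor, dienophile). The hydroperoxide therefore has to be made last, the angelate second to last, and the propenoate after any cycloaddition. The 5-hydroperoxy-4(15)-ene unit is the retron of an ene reaction of oxygen with a C4=C5 alkene bearing the C15 methyl group, which reduces ring A to a 4-methyl-4-en-3-one. The feature that makes the key step possible is the pattern of ring A: oxygen on C3, a one-carbon group on C4 next to quaternary C10, and bare methylenes at C1 and C2. This is the imprint of a 2-silyloxy-3-methyl-1,3-diene (C2=C3–C4=C5) adding to a 1,1-disubstituted alkene (C10=C1), and because C5 and C10 are also joined by C6–C9, the addition can be intramolecular and close both rings. Since C1 is unfunctionalised in **22**, the group that activates C10=C1 must be removable without trace.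

## Retrosynthesis

**22 ⇒ 21.** The C5–O bond is cut, a hydrogen is returned to C15 and the alkene moves to C4=C5 (retro-Schenck ene reaction). No other cut removes the most fragile group in one step, and any earlier introduction of the peroxide would have to survive acylation and oxidation chemistry. The precursor **21** has one stereocentre less and no peroxide. The forward step must bond oxygen to C5 on the α-face and take hydrogen from C15, not from C6 or C3.

**21 ⇒ 18 + 19.** The ester C–O bond at C3 is cut to give allylic alcohol **18** and angelic acid **19**. Placing this second to last exposes the isomerisation-prone Z-enoate to a single further step. The acylation must proceed without a nucleophilic catalyst and with retention at C3.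

**18 ⇒ 17 ⇒ 16 ⇒ 15 ⇒ 14 ⇒ 13.** The C3–H bond is removed (**17**), then the oxidation level of C12 is stepped back through acid **16**, aldehyde **15** and alcohol **14** to the isopropenyl group of (+)-α-cyperone **13**. The isopropenyl group is chosen as the masked propenoate because it is inert to heat and, unlike the propenoate, is not a competing dienophile. Compound **13** has only two stereocentres (C7, C10) and one ring alkene. The forward steps need allylic oxidation at the electron-rich alkene only, and a 1,2-reduction that puts the C3 oxygen β.

**13 ⇒ 12 ⇒ 11.** The C4=C5 alkene is traced to the silyl enol ether **12** (loss of H5), and C1–H to the C1–sulfonyl bond of **11**. The sulfone must be removed before the C3 carbonyl is unveiled, because a 3-keto-1-sulfone would eliminate sulfinate. Both changes erase stereocentres (C1, C5), so only C7 and C10 of **11** matter.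

**11 ⇒ 10 (key cut).** C5–C10 and C1–C2 are cut together (retro-Diels–Alder), opening both rings to the acyclic triene **10** with a single stereocentre. Cutting only one ring (an annulation onto a preformed cyclohexane) would leave the quaternary centre to be made on a ring by alkylation. Here C10 is created as the cycloaddition terminus under control of C7. The forward reaction has to overcome a trisubstituted dienophile and must choose the face of C10 correctly.

**10 ⇒ 9 ⇒ 7 + 8.** The O–Si bond is cut to give enone **9**, then the C4=C5 alkene to give aldehyde **7** and the stabilised ylide **8**. The Wittig reaction is chosen because it is neutral and sets the E geometry the diene needs.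

**7 ⇒ 6 ⇒ 4 + 5.** The aldehyde is masked as the acetal **6**, and the C10=C1 alkene is cut to methyl ketone **4** and sulfonylphosphonate **5**. Making the vinyl sulfone first, with the aldehyde masked, means the phosphonate anion never meets an enone (conjugate addition, intramolecular Michael reaction of the ketone enolate). The sulfone is therefore installed before the enone, at the cost of one acetal hydrolysis.

**4 ⇒ 1.** Both carbonyl carbons (future C10 and C5) come from the ring alkene of (R)-limonene **1**, whose stereocentre becomes C7 unchanged. The cleavage must spare the isopropenyl group and deliver the two carbonyls differentiated.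

## Roads not taken

Alternative 1: Both ring B bonds to C7 (C6–C7, C7–C8) are cut. In the forward sense dimethyl malonate A3 is alkylated twice by the ring A dihalide A2 to give the diester A1. The merits are two robust SN2 alkylations, no high-temperature step, and a C7 centre that becomes epimerisable, so it can be set thermodynamically after loss of one ester. The weak points are three. A2 already contains the C10 quaternary stereocentre, which must come from a separate asymmetric step. A2 also combines an enone with a γ-bromide, inviting SN2′ attack and dienolisation. And after A1 one ester carbon must be removed and the other rebuilt into the three-carbon propenoate (C11–C13), which costs at least five operations. In reliability of ring closure and of the C7 configuration this road is as good as or better than the chosen one. The chosen plan sets against it that C7 and C11–C13 arrive intact from **1**, and that C10 is made and controlled in the same step that closes the rings.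

Alternative 2: Only C1–C10 is cut (retro-oxy-Cope). The potassium alkoxide of the bicyclic vinyl carbinol A5 rearranges, with cleavage of the C3–C8 bridge bond, to the cis-fused octalone A4. The rearrangement is fast and stereospecific: the configuration of C10 and the ring fusion are dictated by the bicyclic framework, which is more secure than the conformational control on which the chosen key step relies. Against this, A5 must be made enantiopure by an asymmetric cycloaddition and a face-selective vinyl addition. A4 also has to be corrected at several points: a surplus C8=C9 alkene, C4 and C5 saturated, and C11 as a protected tertiary alcohol that must be dehydrated regioselectively before the allylic oxidation. The chosen plan has the weaker stereochemical guarantee at C10 but far fewer oxidation-state corrections and no asymmetric step.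

Alternative 3: C7–C8 is cut. On irradiation with hexabutylditin A8, the primary radical generated from iodide A7 adds 6-exo to C7 and expels a sulfonyl radical, giving A6, which is identical with **17** of the chosen route. This closes ring B and unveils the propenoate in a single neutral step, so it would save the four-step isopropenyl oxidation (steps 9–12) and avoid selenium; in end-game economy it is clearly better. Its weak points are three. A7 needs the same de novo quaternary stereocentre as Alternative 1 plus two differentiated side chains. The 6-exo addition to a trisubstituted alkene is slow. And C7 is fixed kinetically, with no later correction. The chosen plan pays with a longer oxidation sequence but takes its stereochemistry from the pool and reaches its key-step precursor in five steps.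

Key step: step 6

Remark on the chemistry: vinyl sulfone **6** is carried forward as its E isomer; any Z isomer from step 2 is assumed to be separable by chromatography.

## Route

Step 1
Reactants: 1 (R)-(+)-limonene
Product: 4 (5R)-7,7-dimethoxy-5-(prop-1-en-2-yl)heptan-2-one, via methoxy hydroperoxide aldehyde 2 (not isolated), via methoxy hydroperoxide acetal 3 (not isolated)
Conditions: O3 (ca. 1 equiv, Sudan Red 7B end point), CH2Cl2/MeOH, −78 °C; TsOH·H2O (cat.), rt; then NaHCO3, Me2S, rt
Reagents that add atoms: ozone, [O-][O+]=O; methanol, CO
Why: Ozone attacks the electron-rich trisubstituted ring alkene before the isopropenyl group (the dye end point limits the dose); Criegee fragmentation in methanol gives the ketone-derived methoxy hydroperoxide 2 and a free aldehyde, acid acetalises only the aldehyde (3), and reduction of the peroxide then unveils the ketone, so the two carbonyls leave the flask differentiated. The stereocentre is untouched.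

Step 2
Reactants: 4 (5R)-7,7-dimethoxy-5-(prop-1-en-2-yl)heptan-2-one; 5 diethyl (phenylsulfonylmethyl)phosphonate
Product: 6 [(1E,5R)-7,7-dimethoxy-2-methyl-5-(prop-1-en-2-yl)hept-1-en-1-yl]sulfonylbenzene
Conditions: 5, n-BuLi, THF, −78 °C; then 4, −78 °C → rt
Reagents that add atoms: none
Why: Horner–Wadsworth–Emmons olefination of the methyl ketone by the lithiated sulfonylphosphonate; the acetal is inert and no other carbonyl is present. The E isomer (sulfonyl trans to the longer chain) should predominate, and the C1 geometry is erased in step 7 in any case.

Step 3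
Reactants: 6 [(1E,5R)-7,7-dimethoxy-2-methyl-5-(prop-1-en-2-yl)hept-1-en-1-yl]sulfonylbenzene
Product: 7 (3R,6E)-6-methyl-7-(phenylsulfonyl)-3-(prop-1-en-2-yl)hept-6-enal
Conditions: 1 M HCl, THF, rt
Reagents that add atoms: water, O
Why: Acid-catalysed acetal hydrolysis; the vinyl sulfone and isopropenyl group tolerate dilute aqueous acid, and the stereocentre is β to the aldehyde and cannot epimerise.

Step 4
Reactants: 7 (3R,6E)-6-methyl-7-(phenylsulfonyl)-3-(prop-1-en-2-yl)hept-6-enal; 8 3-(triphenylphosphoranylidene)butan-2-one
Product: 9 (3E,6R,9E)-3,9-dimethyl-10-(phenylsulfonyl)-6-(prop-1-en-2-yl)deca-3,9-dien-2-one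
Conditions: PhMe, 100 °C
Reagents that add atoms: none
Why: Wittig reaction of a stabilised α-methyl acyl ylide, which gives the E trisubstituted enone (acetyl trans to the chain); the β,β-disubstituted vinyl sulfone is too hindered an acceptor for this weakly nucleophilic ylide.

Step 5
Reactants: 9 (3E,6R,9E)-3,9-dimethyl-10-(phenylsulfonyl)-6-(prop-1-en-2-yl)deca-3,9-dien-2-one
Product: 10 tert-butyl(dimethyl){[(3E,6R,9E)-3,9-dimethyl-10-(phenylsulfonyl)-6-(prop-1-en-2-yl)deca-1,3,9-trien-2-yl]oxy}silane
Conditions: TBSOTf, Et3N, CH2Cl2, −78 → 0 °C
Reagents that add atoms: tert-butyldimethylsilyl trifluoromethanesulfonate, CC(C)(C)[Si](C)(C)OS(=O)(=O)C(F)(F)F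
Why: Soft enolisation: O-silylation activates only the ketone and the amine removes an α′-methyl proton, giving the cross-conjugated 2-silyloxydiene with the C4=C5 geometry retained. Triethylamine is too weak to deprotonate or isomerise the vinyl sulfone, which is why amide bases are avoided.

Step 6
Reactants: 10 tert-butyl(dimethyl){[(3E,6R,9E)-3,9-dimethyl-10-(phenylsulfonyl)-6-(prop-1-en-2-yl)deca-1,3,9-trien-2-yl]oxy}silane
Product: 11 3-(tert-butyldimethylsilyloxy)-1β-(phenylsulfonyl)-5α-eudesma-3,11-diene
Conditions: PhMe (0.01 M), BHT (cat.), N,O-bis(trimethylsilyl)acetamide (0.1 equiv), sealed tube, 190 °C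
Reagents that add atoms: none
Why: A concerted, asynchronous normal-demand [4+2] cycloaddition of the silyloxydiene C2=C3–C4=C5 with the sulfone-activated alkene C10=C1; the closest known reaction type is the thermal intramolecular Diels–Alder reaction of a 2-silyloxy-1,3,9-decatriene with a vinyl sulfone serving as a removable ethylene equivalent. Ring B closes through C5–C10 as the six-membered ring of the four-carbon tether (C6–C9) in a chair, and ring A closes through C1–C2 as the cyclohexene silyl enol ether. The tether allows only the fused mode, although this pairs the more nucleophilic diene terminus C2 with the sulfone-bearing carbon C1, which is why 190 °C is needed. C10 is set by C7: with isopropenyl equatorial and C1 (not the methyl group) equatorial on the forming ring B, the methyl group becomes axial and cis to isopropenyl. C5 follows from the E diene and the exo position of the tether (H5 anti to the C10 methyl group, trans fusion), and C1 from the E sulfone by suprafacial addition with sulfonyl endo and cis to the methyl group. The selectivity that matters is the face of C10 relative to C7, because C1 and C5 are erased in steps 7 and 8; the trans-fused chair and the cis-fused chair with C1 equatorial both deliver it, and only a chair with C1 axial or isopropenyl axial does not. BHT suppresses radical polymerisation and the silylating scavenger protects the dienol ether from traces of acid and water.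

Step 7
Reactants: 11 3-(tert-butyldimethylsilyloxy)-1β-(phenylsulfonyl)-5α-eudesma-3,11-diene
Product: 12 3-(tert-butyldimethylsilyloxy)-5α-eudesma-3,11-diene
Conditions: 6% Na(Hg), Na2HPO4, MeOH/THF, −20 → 0 °C
Reagents that add atoms: none
Why: Reductive desulfonylation by electron transfer: the sulfone radical anion loses benzenesulfinate and the C1 radical is reduced and protonated by methanol. It is done while C3 is still a silyl enol ether, since a free 3-ketone would make the sulfone a β-leaving group; the phosphate buffer spares the enol ether.

Step 8
Reactants: 12 3-(tert-butyldimethylsilyloxy)-5α-eudesma-3,11-diene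
Product: 13 (+)-α-cyperone (eudesma-4,11-dien-3-one)
Conditions: Pd(OAc)2 (1.1 equiv), MeCN, rt → 40 °C
Reagents that add atoms: none
Why: Saegusa–Ito oxidation: transmetalation gives the divalent palladium enolate bound at C4, and syn β-hydride elimination of the 5α-hydrogen gives the conjugated tetrasubstituted enone with release of zerovalent palladium. C5 becomes sp2, so the ring-fusion outcome of step 6 no longer matters.

Step 9
Reactants: 13 (+)-α-cyperone (eudesma-4,11-dien-3-one)
Product: 14 12-hydroxyeudesma-4,11(13)-dien-3-one
Conditions: SeO2 (0.5 equiv), t-BuOOH (2 equiv), CH2Cl2, 0 °C → rt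
Reagents that add atoms: selenium dioxide, O=[Se]=O; tert-butyl hydroperoxide, CC(C)(C)OO
Why: Allylic hydroxylation by SeO2 with t-BuOOH as reoxidant (ene reaction at the terminal CH2 of the electron-rich isopropenyl group, then [2,3]-sigmatropic shift), which places oxygen on the methyl carbon and restores the 1,1-disubstituted alkene; the electron-poor enone alkene reacts much more slowly. Any 12-aldehyde formed alongside converges in step 10.

Step 10
Reactants: 14 12-hydroxyeudesma-4,11(13)-dien-3-one
Product: 15 3-oxoeudesma-4,11(13)-dien-12-al
Conditions: MnO2 (activated, excess), CH2Cl2, rt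
Reagents that add atoms: none
Why: Chemoselective oxidation of the primary allylic alcohol on MnO2; no other alcohol is present.

Step 11
Reactants: 15 3-oxoeudesma-4,11(13)-dien-12-al
Product: 16 3-oxoeudesma-4,11(13)-dien-12-oic acid
Conditions: NaClO2, NaH2PO4, 2-methylbut-2-ene, t-BuOH/H2O, 0 °C → rt
Reagents that add atoms: sodium chlorite, [Na+].[O-]Cl=O
Why: Pinnick oxidation of the enal through its chlorous acid adduct; 2-methylbut-2-ene traps the hypochlorous acid, so the alkenes and the enone are untouched.

Step 12
Reactants: 16 3-oxoeudesma-4,11(13)-dien-12-oic acid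
Product: 17 methyl 3-oxoeudesma-4,11(13)-dien-12-oate
Conditions: MeI, K2CO3, DMF, rt
Reagents that add atoms: iodomethane, CI
Why: SN2 O-alkylation of the potassium carboxylate; carbonate is too weak a base to enolise the enone to a useful extent.

Step 13
Reactants: 17 methyl 3-oxoeudesma-4,11(13)-dien-12-oate
Product: 18 methyl 3β-hydroxyeudesma-4,11(13)-dien-12-oate
Conditions: NaBH4, CeCl3·7H2O, MeOH, −78 → −20 °C
Reagents that add atoms: none
Why: Luche reduction: the CeCl3-modified borohydride adds 1,2 to the enone and leaves the propenoate ester alone at low temperature. As with 4-en-3-ones of the steroid series, hydride arrives pseudo-axially from the α-face and gives the pseudo-equatorial 3β-alcohol (3S).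

Step 14
Reactants: 18 methyl 3β-hydroxyeudesma-4,11(13)-dien-12-oate; 19 angelic acid
Product: 21 methyl 3β-angeloyloxyeudesma-4,11(13)-dien-12-oate, via angelic 2,4,6-trichlorobenzoic anhydride 20 (not isolated)
Conditions: 19, 2,4,6-Cl3C6H2COCl, Et3N, PhMe, rt; then 18, PhMe, 80 °C
Reagents that add atoms: none
Why: Yamaguchi-type esterification through mixed anhydride 20, run without a nucleophilic pyridine catalyst because such catalysts isomerise angelates to tiglates by conjugate addition and elimination. The alcohol attacks the angeloyl carbonyl, since the other carbonyl is flanked by two ortho chlorines; C3 is retained (O-acylation).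

Step 15
Reactants: 21 methyl 3β-angeloyloxyeudesma-4,11(13)-dien-12-oate
Product: 22 methyl 3β-angeloyloxy-5α-hydroperoxyeudesma-4(15),11(13)-dien-12-oate
Conditions: O2, 5,10,15,20-tetraphenylporphyrin (cat.), CH2Cl2, visible light (>500 nm), −20 °C; no reductive work-up
Reagents that add atoms: dioxygen, O=O
Why: Schenck ene reaction of singlet oxygen with the only electron-rich tetrasubstituted alkene; oxygen should bond to C5 on the α-face, anti to the axial C10 methyl group, with transfer of a hydrogen from the freely rotating C15 methyl group, which sets 5S and the exocyclic C4=C15 alkene. The competing hydrogens are poorly placed or deactivated (on the α-face the C6 hydrogen is equatorial, and the C3 hydrogen is geminal to the acyloxy group). A low-triplet-energy sensitiser and long-wavelength light should avoid Z→E isomerisation of the angelate.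

## Compound list

1 | (R)-(+)-limonene, (4R)-1-methyl-4-(prop-1-en-2-yl)cyclohex-1-ene | CC1=CC[C@@H](CC1)C(C)=C | starting material
2 | (3R)-6-hydroperoxy-6-methoxy-3-(prop-1-en-2-yl)heptanal (both C6 epimers) | CC(=C)[C@@H](CC=O)CCC(C)(OC)OO | intermediate
3 | (3R)-6-hydroperoxy-1,1,6-trimethoxy-3-(prop-1-en-2-yl)heptane (both C6 epimers) | CC(=C)[C@@H](CC(OC)OC)CCC(C)(OC)OO | intermediate
4 | (5R)-7,7-dimethoxy-5-(prop-1-en-2-yl)heptan-2-one | CC(=C)[C@@H](CC(OC)OC)CCC(C)=O | intermediate
5 | diethyl (phenylsulfonylmethyl)phosphonate | CCOP(=O)(CS(=O)(=O)c1ccccc1)OCC | starting material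
6 | [(1E,5R)-7,7-dimethoxy-2-methyl-5-(prop-1-en-2-yl)hept-1-en-1-yl]sulfonylbenzene | CC(=C)[C@@H](CC(OC)OC)CC/C(C)=C/S(=O)(=O)c1ccccc1 | intermediate
7 | (3R,6E)-6-methyl-7-(phenylsulfonyl)-3-(prop-1-en-2-yl)hept-6-enal | CC(=C)[C@@H](CC=O)CC/C(C)=C/S(=O)(=O)c1ccccc1 | intermediate
8 | 3-(triphenylphosphoranylidene)butan-2-one | CC(=O)C(C)=P(c1ccccc1)(c1ccccc1)c1ccccc1 | starting material
9 | (3E,6R,9E)-3,9-dimethyl-10-(phenylsulfonyl)-6-(prop-1-en-2-yl)deca-3,9-dien-2-one | CC(=C)[C@@H](C/C=C(\C)C(C)=O)CC/C(C)=C/S(=O)(=O)c1ccccc1 | intermediate
10 | tert-butyl(dimethyl){[(3E,6R,9E)-3,9-dimethyl-10-(phenylsulfonyl)-6-(prop-1-en-2-yl)deca-1,3,9-trien-2-yl]oxy}silane | CC(=C)[C@@H](C/C=C(\C)C(=C)O[Si](C)(C)C(C)(C)C)CC/C(C)=C/S(=O)(=O)c1ccccc1 | intermediate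
11 | 3-(tert-butyldimethylsilyloxy)-1β-(phenylsulfonyl)-5α-eudesma-3,11-diene (trans-fused; 5α-H, 10β-CH3, 7β-isopropenyl) | CC(=C)[C@@H]1CC[C@@]2(C)[C@H](S(=O)(=O)c3ccccc3)CC(O[Si](C)(C)C(C)(C)C)=C(C)[C@@H]2C1 | intermediate
12 | 3-(tert-butyldimethylsilyloxy)-5α-eudesma-3,11-diene | CC(=C)[C@@H]1CC[C@@]2(C)CCC(O[Si](C)(C)C(C)(C)C)=C(C)[C@@H]2C1 | intermediate
13 | (+)-α-cyperone, (4aS,7R)-1,4a-dimethyl-7-(prop-1-en-2-yl)-4,4a,5,6,7,8-hexahydronaphthalen-2(3H)-one | CC(=C)[C@@H]1CC[C@@]2(C)CCC(=O)C(C)=C2C1 | intermediate
14 | 12-hydroxyeudesma-4,11(13)-dien-3-one (7β side chain, 10β-CH3) | C=C(CO)[C@@H]1CC[C@@]2(C)CCC(=O)C(C)=C2C1 | intermediate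
15 | 3-oxoeudesma-4,11(13)-dien-12-al | C=C(C=O)[C@@H]1CC[C@@]2(C)CCC(=O)C(C)=C2C1 | intermediate
16 | 3-oxoeudesma-4,11(13)-dien-12-oic acid | C=C(C(=O)O)[C@@H]1CC[C@@]2(C)CCC(=O)C(C)=C2C1 | intermediate
17 | methyl 3-oxoeudesma-4,11(13)-dien-12-oate | C=C(C(=O)OC)[C@@H]1CC[C@@]2(C)CCC(=O)C(C)=C2C1 | intermediate
18 | methyl 3β-hydroxyeudesma-4,11(13)-dien-12-oate | C=C(C(=O)OC)[C@@H]1CC[C@@]2(C)CC[C@H](O)C(C)=C2C1 | intermediate
19 | angelic acid, (2Z)-2-methylbut-2-enoic acid | C/C=C(/C)C(=O)O | starting material
20 | (2Z)-2-methylbut-2-enoic 2,4,6-trichlorobenzoic anhydride | C/C=C(/C)C(=O)OC(=O)c1c(Cl)cc(Cl)cc1Cl | intermediate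
21 | methyl 3β-[(2Z)-2-methylbut-2-enoyloxy]eudesma-4,11(13)-dien-12-oate | C=C(C(=O)OC)[C@@H]1CC[C@@]2(C)CC[C@H](OC(=O)/C(C)=C\C)C(C)=C2C1 | intermediate
22 | methyl 3β-angeloyloxy-5α-hydroperoxyeudesma-4(15),11(13)-dien-12-oate (3S,5S,7R,10S) | C=C(C(=O)OC)[C@@H]1CC[C@@]2(C)CC[C@H](OC(=O)/C(C)=C\C)C(=C)[C@]2(OO)C1 | target

## Step count and risks

Total: 15 steps. Longest linear sequence: 15 steps from **1**; compounds **5**, **8** and **19** are purchased.

**Step 6 (key step).** Two things may go wrong. The cycloaddition may be too slow, because the tether enforces the electronically unfavourable orientation and the dienophile is trisubstituted, so thermal decomposition or hydrolysis of the dienol ether can overtake it. Alternatively, the chair with C1 axial may compete and erode the facial selectivity at C10. Epimers at C10 would be separable as diastereomers at the stage of **13**, but the material would be lost. The fallback sets out from **1** and returns at **13**, replacing the cycloaddition by an annulation onto a preformed ring. Epoxidation (mCPBA) gives limonene 1,2-oxide F1, and Meinwald rearrangement (ZnBr2, PhMe) gives (5R)-dihydrocarvone F2. Condensation with (R)-1-phenylethylamine gives the imine F3, whose enamine tautomer adds to pent-1-en-3-one at the more substituted α-carbon under control of the amine to give the adduct imine F4. Aqueous acetic acid hydrolyses it to the 1,5-diketone F5, and aldol condensation (NaOMe, MeOH) closes ring A to **13**. This gives up the two-ring cascade but uses only known chemistry.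

**Step 15.** The ene reaction may spread over the three allylic positions: besides C15, the α-hydrogen at C3 is axial and on the attacked face, and C6 also offers a hydrogen. The tertiary allylic hydroperoxide may also be lost on purification. No regiospecific substitute for the ene reaction is available in a few steps, so the fallback changes the substrate and the order; it sets out from **18** and returns at **22**. Acylation with trifluoroacetic anhydride gives the 3β-trifluoroacetate F6, in which the C3 hydrogen is more strongly deactivated and no angelate is exposed to the sensitiser. Photooxygenation gives the 5α-hydroperoxide F7, and 2-methoxypropene with pyridinium p-toluenesulfonate protects it as the peroxyketal F8. Methanolysis (NaHCO3, MeOH) frees the 3β-alcohol F9, acylation with **20** as in step 14 gives the angelate peroxyketal F10, and aqueous acetic acid releases **22**. This route is five steps longer and does not remove the C6 channel.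

**Step 2.** The stabilised phosphonate carbanion may add sluggishly to the enolisable methyl ketone, giving incomplete conversion, and may give a poor E/Z ratio. The fallback sets out from **4** and returns at **6**. It is a Peterson olefination with lithiated (trimethylsilyl)methyl phenyl sulfone (n-BuLi, THF, −78 °C → rt), a smaller and more nucleophilic carbanion whose adduct eliminates silanolate in the same flask. The Z isomer would still have to be removed.

**Step 8.** Transmetalation of the hindered tetrasubstituted tert-butyldimethylsilyl enol ether may be slow, and β-hydride elimination may take a C15 hydrogen instead of H5, giving the exocyclic enone. The fallback sets out from **12** and returns at **13**. N-Bromosuccinimide (THF, −78 → 0 °C) converts the enol ether regiospecifically into 4-bromo-5α-eudesm-11-en-3-one F11, and dehydrobromination (Li2CO3, LiBr, DMF, 120 °C) gives the conjugated enone under thermodynamic control.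

**Step 9.** Oxidation may also occur at the C7 methine, at C6 (γ to the enone) or further at C12, lowering the yield of **14**. The fallback sets out from **13** and returns at **15**. Ene-type chlorination with hypochlorous acid (Ca(OCl)2, solid CO2, CH2Cl2/H2O, 0 °C) gives 12-chloroeudesma-4,11(13)-dien-3-one F12, and oxidation of the allylic chloride with 4-methylmorpholine N-oxide (MeCN, rt) gives the enal directly.

## Further compounds

F1 | step 6 | limonene 1,2-oxide (cis/trans mixture) | CC12OC1C[C@@H](CC2)C(C)=C
F2 | step 6 | (5R)-2-methyl-5-(prop-1-en-2-yl)cyclohexan-1-one (dihydrocarvone, C2 epimers) | CC1C(=O)C[C@@H](CC1)C(C)=C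
F3 | step 6 | N-[(1R)-1-phenylethyl]imine of F2 | CC1C(=N[C@H](C)c2ccccc2)C[C@@H](CC1)C(C)=C
F4 | step 6 | N-[(1R)-1-phenylethyl]imine of F5 (Michael adduct) | CC(=C)[C@@H]1CC[C@@](C)(CCC(=O)CC)C(=N[C@H](C)c2ccccc2)C1
F5 | step 6 | 2-methyl-2-(3-oxopentyl)-5-(prop-1-en-2-yl)cyclohexan-1-one (methyl cis to isopropenyl) | CC(=C)[C@@H]1CC[C@@](C)(CCC(=O)CC)C(=O)C1
F6 | step 15 | methyl 3β-(trifluoroacetoxy)eudesma-4,11(13)-dien-12-oate | C=C(C(=O)OC)[C@@H]1CC[C@@]2(C)CC[C@H](OC(=O)C(F)(F)F)C(C)=C2C1
F7 | step 15 | methyl 5α-hydroperoxy-3β-(trifluoroacetoxy)eudesma-4(15),11(13)-dien-12-oate | C=C(C(=O)OC)[C@@H]1CC[C@@]2(C)CC[C@H](OC(=O)C(F)(F)F)C(=C)[C@]2(OO)C1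
F8 | step 15 | methyl 5α-[(2-methoxypropan-2-yl)peroxy]-3β-(trifluoroacetoxy)eudesma-4(15),11(13)-dien-12-oate | C=C(C(=O)OC)[C@@H]1CC[C@@]2(C)CC[C@H](OC(=O)C(F)(F)F)C(=C)[C@]2(OOC(C)(C)OC)C1
F9 | step 15 | methyl 3β-hydroxy-5α-[(2-methoxypropan-2-yl)peroxy]eudesma-4(15),11(13)-dien-12-oate | C=C(C(=O)OC)[C@@H]1CC[C@@]2(C)CC[C@H](O)C(=C)[C@]2(OOC(C)(C)OC)C1
F10 | step 15 | methyl 3β-angeloyloxy-5α-[(2-methoxypropan-2-yl)peroxy]eudesma-4(15),11(13)-dien-12-oate | C=C(C(=O)OC)[C@@H]1CC[C@@]2(C)CC[C@H](OC(=O)/C(C)=C\C)C(=C)[C@]2(OOC(C)(C)OC)C1
F0 | step 2 | none | none
F11 | step 8 | 4-bromo-5α-eudesm-11-en-3-one (C4 epimers) | CC(=C)[C@@H]1CC[C@@]2(C)CCC(=O)C(C)(Br)[C@@H]2C1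
F12 | step 9 | 12-chloroeudesma-4,11(13)-dien-3-one | C=C(CCl)[C@@H]1CC[C@@]2(C)CCC(=O)C(C)=C2C1
A1 | alternative 1 | dimethyl 3-oxo-11,12,13-trinoreudesm-4-ene-7,7-dicarboxylate | COC(=O)C1(C(=O)OC)CC[C@@]2(C)CCC(=O)C(C)=C2C1
A2 | alternative 1 | (4R)-3-(bromomethyl)-4-(2-iodoethyl)-2,4-dimethylcyclohex-2-en-1-one | ICC[C@@]1(C)CCC(=O)C(C)=C1CBr
A3 | alternative 1 | dimethyl malonate | COC(=O)CC(=O)OC
A4 | alternative 2 | 11-(triethylsilyloxy)-5β-eudesm-8-en-3-one | CC(C)(O[Si](CC)(CC)CC)[C@@H]1C=C[C@@]2(C)CCC(=O)[C@@H](C)[C@H]2C1
A5 | alternative 2 | 3,5-dimethyl-7-[2-(triethylsilyloxy)propan-2-yl]-2-vinylbicyclo[2.2.2]oct-5-en-2-ol (vinyl syn to the ring alkene) | C=C[C@]1(O)[C@@H](C)[C@H]2C[C@H](C(C)(C)O[Si](CC)(CC)CC)[C@@H]1C=C2C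
A6 | alternative 3 | methyl 3-oxoeudesma-4,11(13)-dien-12-oate (identical with 17) | C=C(C(=O)OC)[C@@H]1CC[C@@]2(C)CCC(=O)C(C)=C2C1
A7 | alternative 3 | methyl (2Z)-4-[(6R)-6-(2-iodoethyl)-2,6-dimethyl-3-oxocyclohex-1-en-1-yl]-2-(phenylsulfonylmethyl)but-2-enoate | ICC[C@@]1(C)CCC(=O)C(C)=C1C/C=C(\CS(=O)(=O)c2ccccc2)C(=O)OC
A8 | alternative 3 | hexabutylditin | CCCC[Sn](CCCC)(CCCC)[Sn](CCCC)(CCCC)CCCC
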